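**Retrosynthetic overview**
The route rests on the hexasubstituted benzene ring C4a–C5–C6–C7–C8–C8a, whose two oxygens (C5, C8a) sit 1,3 across the carbon-bearing C4a. A vinylketene plus siloxyalkyne benzannulation writes exactly this pattern and leaves the C8a hydroxyl free and the C5 oxygen silylated, so only O1 can later close the pyran ring.
The arene is therefore cut into two open-chain pieces: a siloxyalkyne from geranyl acetate (C5, C4a and the C4–C3–C2 chain) and a 2-diazo-3-oxo ester from 4-methylpent-3-en-1-ol (C8a, C6, C7, C8, carboxyl, methyl, prenyl).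
The O1–C2 bond is disconnected to a phenol and an (E)-allylic methyl carbonate (asymmetric palladium allylic etherification, sets C2), and the diene to a 2-vinylchroman plus 1-bromo-2-methylpropene (Heck).
Ring order: benzene ring first, pyran ring second, dienyl side chain last; one fluoride step then frees the phenol and the acid.

Key step: step 12

Assumption: the (R,R) ligand is taken to deliver the (R)-chroman from the (E)-carbonate; the sense is to be confirmed by correlation on the first run, and the mirror-image ligand is used if it is opposite.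

**Route**

Step 1
Reactants: 1 geranyl acetate
Product: 2 (E)-5-(3,3-dimethyloxiran-2-yl)-3-methylpent-2-enyl acetate (6,7-epoxygeranyl acetate; racemic at the epoxide carbon)
Conditions: mCPBA, CH2Cl2, 0 °C
Reagents that add atoms: mCPBA, OOC(=O)c1cccc(Cl)c1
Why: In this Prilezhaev epoxidation the electron-rich distal alkene should react faster than the 2,3-alkene, which is deactivated by the allylic acetate; the racemic epoxide carbon is removed in step 2.

Step 2
Reactants: 2 6,7-epoxygeranyl acetate
Product: 3 (E)-6-acetoxy-4-methylhex-4-enal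
Conditions: H5IO6, THF/Et2O, 0 °C
Reagents that add atoms: none
Why: Periodic acid opens the epoxide with water at the tertiary carbon and cleaves the glycol (Malaprade-type cleavage), so the aldehyde keeps the epoxide oxygen and acetone is lost, while the allylic acetate and the (E)-alkene are untouched.

Step 3
Reactants: 3 (E)-6-acetoxy-4-methylhex-4-enal
Product: 5 (E)-3-methylhept-2-en-6-yn-1-ol, via enyne acetate 4 (not isolated)
Conditions: dimethyl (1-diazo-2-oxopropyl)phosphonate, K2CO3, MeOH, 0 °C to rt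
Reagents that add atoms: dimethyl (1-diazo-2-oxopropyl)phosphonate, COP(=O)(OC)C(=[N+]=[N-])C(C)=O
Why: The Ohira–Bestmann variant of the Seyferth–Gilbert homologation turns the aldehyde into the terminal alkyne 4, and the same K2CO3/MeOH medium should transesterify the allylic acetate so that the free alcohol is obtained in one operation.

Step 4
Reactants: 5 (E)-3-methylhept-2-en-6-yn-1-ol
Product: 6 tert-butyldimethyl{[(E)-3-methylhept-2-en-6-ynyl]oxy}silane
Conditions: TBSCl, imidazole, CH2Cl2, 0 °C to rt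
Reagents that add atoms: tert-butyldimethylsilyl chloride, CC(C)(C)[Si](C)(C)Cl
Why: Imidazole-promoted silylation of the primary alcohol protects it against the organolithium and peroxide reagents of step 5.

Step 5
Reactants: 6 TBS ether of (E)-3-methylhept-2-en-6-yn-1-ol
Product: 9 tert-butyldimethyl{[(E)-3-methyl-7-(triisopropylsilyloxy)hept-2-en-6-ynyl]oxy}silane (the siloxyalkyne), via lithium acetylide 7 (not isolated), via lithium ynolate 8 (not isolated)
Conditions: n-BuLi, THF, −78 °C; t-BuOOLi (from t-BuOOH and LiN(SiMe3)2), −78 to 0 °C; TIPSOTf, −78 to 0 °C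
Reagents that add atoms: tert-butyl hydroperoxide (as its lithium salt), CC(C)(C)OO; triisopropylsilyl trifluoromethanesulfonate, CC(C)[Si](OS(=O)(=O)C(F)(F)F)(C(C)C)C(C)C
Why: The acetylide 7 attacks the electrophilic oxygen of lithium tert-butyl peroxide to give the ynolate 8 (oxenoid oxidation of an acetylide), and the hard, bulky silyl triflate should trap 8 on oxygen to give a triisopropylsiloxyalkyne robust enough to purify.

Step 6
Reactants: 10 4-methylpent-3-en-1-ol
Product: 11 4-methylpent-3-enal
Conditions: Dess–Martin periodinane, CH2Cl2, 0 °C to rt; used at once as a dried solution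
Reagents that add atoms: none
Why: Dess–Martin oxidation under near-neutral conditions should give the β,γ-unsaturated aldehyde without moving the alkene into conjugation.

Step 7
Reactants: 11 4-methylpent-3-enal; 12 triethyl 2-phosphonopropionate
Product: 13 ethyl (E)-2,6-dimethylhepta-2,5-dienoate
Conditions: 12, NaH, THF, 0 °C; then 11, −78 to 0 °C
Reagents that add atoms: none
Why: The Horner–Wadsworth–Emmons olefination with an α-methyl phosphonoacetate should give the trisubstituted (E)-enoate, and adding the aldehyde cold to the preformed anion limits enolisation of 11.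

Step 8
Reactants: 13 ethyl (E)-2,6-dimethylhepta-2,5-dienoate
Product: 14 (E)-2,6-dimethylhepta-2,5-dienoic acid
Conditions: LiOH, THF/MeOH/H2O, rt; then dilute HCl
Reagents that add atoms: lithium hydroxide, [Li+].[OH-]
Why: Saponification at room temperature cleaves the ethyl ester without deprotonating the doubly allylic CH2, so the skipped diene and the (E)-geometry are kept.

Step 9
Reactants: 14 (E)-2,6-dimethylhepta-2,5-dienoic acid; 15 Meldrum's acid
Product: 16 5-[(E)-1-hydroxy-2,6-dimethylhepta-2,5-dienylidene]-2,2-dimethyl-1,3-dioxane-4,6-dione (acyl Meldrum's acid, enol form)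
Conditions: DCC, DMAP, CH2Cl2, 0 °C to rt; cold aqueous KHSO4 wash
Reagents that add atoms: none
Why: Carbodiimide activation and DMAP-mediated C-acylation of Meldrum's acid is the standard entry to β-keto ester precursors and tolerates the α-branched enoic acid.

Step 10
Reactants: 16 acyl Meldrum's acid
Product: 18 2-(trimethylsilyl)ethyl (E)-4,8-dimethyl-3-oxonona-4,7-dienoate, via acylketene 17 (not isolated)
Conditions: Me3SiCH2CH2OH, toluene, 90 °C
Reagents that add atoms: 2-(trimethylsilyl)ethanol, C[Si](C)(C)CCO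
Why: Thermal retro-[4+2] fragmentation of 16 releases acetone and CO2 to give the acylketene 17, which the alcohol traps as the β-keto ester (acyl Meldrum's acid alcoholysis).

Step 11
Reactants: 18 β-keto ester
Product: 19 2-(trimethylsilyl)ethyl (E)-2-diazo-4,8-dimethyl-3-oxonona-4,7-dienoate
Conditions: 4-acetamidobenzenesulfonyl azide, Et3N, MeCN, 0 °C to rt
Reagents that add atoms: 4-acetamidobenzenesulfonyl azide, CC(=O)Nc1ccc(cc1)S(=O)(=O)N=[N+]=[N-]
Why: Regitz diazo transfer to the active methylene of a β-keto ester is reliable and leaves the alkenes and the silylethyl ester alone.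

Step 12
Reactants: 9 siloxyalkyne; 19 2-diazo-3-oxo ester
Product: 24 2-(trimethylsilyl)ethyl 3-[(E)-5-(tert-butyldimethylsilyloxy)-3-methylpent-3-enyl]-4-hydroxy-6-methyl-5-(3-methylbut-2-enyl)-2-(triisopropylsilyloxy)benzoate, via vinylketene 20 (not isolated), via vinylcyclobutenone 21 (not isolated), via dienylketene 22 (not isolated), via cyclohexadienone 23 (not isolated)
Conditions: 19 (1.3 equiv), hν (medium-pressure Hg lamp, Vycor filter), degassed ClCH2CH2Cl, rt; then 80 °C
Reagents that add atoms: none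
Why: Proposed new method: light expels N2 from 19 and the Wolff shift of the alkenyl group to the carbene carbon (bond C6–C7) gives the ester-substituted vinylketene 20, to whose carbonyl carbon the alkyl-bearing carbon of the polarised siloxyalkyne 9 adds, closing a [2+2] across the ketene C=C (bonds C4a–C8a and C5–C6) to the 4-vinylcyclobutenone 21, which opens by 4π electrocyclic ring opening to the dienylketene 22. The closest known reaction type is the photo-Wolff variant of the Danheiser benzannulation of unsaturated α-diazo ketones with trialkylsiloxyalkynes, which has not been shown with a 2-diazo-3-oxo ester as the ketene source. The benzene ring is closed by 6π electrocyclisation of 22 (bond C8–C8a) and the cyclohexadienone 23 tautomerises to the phenol, so every one of the six ring positions is fixed by the connectivity of the two partners. No stereocentre is formed, the transient ones in 21 and 23 being lost on aromatisation. The step needs migration of the alkenyl and not the alkoxy group, and ring closure of the ketene–ynol ether adduct through carbon and not through the ester oxygen (hetero-[4+2]); the higher migratory aptitude of carbon groups, the strong donor polarisation of the ynol ether and the weak heterodiene character of an ester C=O should secure both, and the (E)-alkene of 19 places hydrogen, not the prenyl CH2, on the inside of the closing triene.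

Step 13
Reactants: 24 benzannulation product
Product: 25 2-(trimethylsilyl)ethyl 4-hydroxy-3-[(E)-5-hydroxy-3-methylpent-3-enyl]-6-methyl-5-(3-methylbut-2-enyl)-2-(triisopropylsilyloxy)benzoate
Conditions: PPTS (cat.), MeOH, rt
Reagents that add atoms: none
Why: Mild acid-catalysed methanolysis (selective desilylation) should remove the unhindered primary TBS ether much faster than the aryl TIPS ether, which is shielded by two ortho substituents, and does not affect the silylethyl ester.

Step 14
Reactants: 25 allylic alcohol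
Product: 26 2-(trimethylsilyl)ethyl 4-hydroxy-3-[(E)-5-(methoxycarbonyloxy)-3-methylpent-3-enyl]-6-methyl-5-(3-methylbut-2-enyl)-2-(triisopropylsilyloxy)benzoate
Conditions: ClCO2Me (1.1 equiv), pyridine, CH2Cl2, −20 to 0 °C
Reagents that add atoms: methyl chloroformate, COC(=O)Cl
Why: Chloroformate acylation with pyridine and no acyl-transfer catalyst should take the unhindered primary allylic alcohol in preference to the phenol, whose hydroxyl is flanked by two ortho alkyl groups (chemoselective carbonate formation).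

Step 15
Reactants: 26 phenol allylic carbonate
Product: 27 2-(trimethylsilyl)ethyl (R)-2,7-dimethyl-8-(3-methylbut-2-enyl)-5-(triisopropylsilyloxy)-2-vinylchroman-6-carboxylate
Conditions: Pd2(dba)3·CHCl3 (cat.), (R,R)-DACH-phenyl Trost ligand, AcOH, CH2Cl2, rt
Reagents that add atoms: none
Why: Zerovalent palladium ionises the carbonate and the phenol attacks the π-allyl at its tertiary terminus, the only one that gives a six-membered ring (Trost asymmetric allylic alkylation with an oxygen nucleophile), the C2 stereocentre being set by the chiral diphosphine, which selects the faster-cyclising diastereomeric π-allyl complex.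

Step 16
Reactants: 27 (R)-2-vinylchroman; 28 1-bromo-2-methylpropene
Product: 29 2-(trimethylsilyl)ethyl (R)-2,7-dimethyl-2-[(E)-4-methylpenta-1,3-dienyl]-8-(3-methylbut-2-enyl)-5-(triisopropylsilyloxy)chroman-6-carboxylate
Conditions: 28 (3 equiv), Pd(OAc)2 (cat.), n-Bu4NCl, NaHCO3, DMF, 70 °C, sealed tube
Reagents that add atoms: none
Why: In this Heck reaction the alkenylpalladium bromide from 28 adds to the terminal carbon of the vinyl group and syn β-hydride elimination gives the (E)-diene, the quaternary C2 offering no other hydrogen, while the phosphine-free conditions keep zerovalent palladium from re-ionising the tertiary allylic aryl ether, so C2 is not scrambled.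

Step 17
Reactants: 29 protected dienylchroman
Product: 30 (R)-5-hydroxy-2,7-dimethyl-2-[(E)-4-methylpenta-1,3-dienyl]-8-(3-methylbut-2-enyl)chroman-6-carboxylic acid (target CNP0137659.1)
Conditions: TBAF, THF, 0 °C to rt; cold dilute HCl to pH 3–4
Reagents that add atoms: none
Why: Fluoride cleaves the aryl silyl ether and triggers β-elimination of the 2-(trimethylsilyl)ethyl ester (loss of ethylene and Me3SiF) in one non-acidic operation that spares the acid-labile tertiary dienylic aryl ether and the salicylic acid.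

**Compound list**
1 | geranyl acetate | CC(C)=CCC/C(C)=C/COC(C)=O | starting material
2 | (E)-5-(3,3-dimethyloxiran-2-yl)-3-methylpent-2-enyl acetate (racemic) | CC1(C)OC1CC/C(C)=C/COC(C)=O | intermediate
3 | (E)-6-acetoxy-4-methylhex-4-enal | O=CCC/C(C)=C/COC(C)=O | intermediate
4 | (E)-3-methylhept-2-en-6-ynyl acetate | C#CCC/C(C)=C/COC(C)=O | intermediate
5 | (E)-3-methylhept-2-en-6-yn-1-ol | C#CCC/C(C)=C/CO | intermediate
6 | tert-butyldimethyl{[(E)-3-methylhept-2-en-6-ynyl]oxy}silane | C#CCC/C(C)=C/CO[Si](C)(C)C(C)(C)C | intermediate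
7 | lithium acetylide of 6 | [Li]C#CCC/C(C)=C/CO[Si](C)(C)C(C)(C)C | intermediate
8 | lithium (E)-7-(tert-butyldimethylsilyloxy)-5-methylhept-5-en-1-yn-1-olate (ynolate) | [Li+].[O-]C#CCC/C(C)=C/CO[Si](C)(C)C(C)(C)C | intermediate
9 | tert-butyldimethyl{[(E)-3-methyl-7-(triisopropylsilyloxy)hept-2-en-6-ynyl]oxy}silane | CC(C)[Si](OC#CCC/C(C)=C/CO[Si](C)(C)C(C)(C)C)(C(C)C)C(C)C | intermediate
10 | 4-methylpent-3-en-1-ol | CC(C)=CCCO | starting material
11 | 4-methylpent-3-enal | CC(C)=CCC=O | intermediate
12 | triethyl 2-phosphonopropionate | CCOC(=O)C(C)P(=O)(OCC)OCC | starting material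
13 | ethyl (E)-2,6-dimethylhepta-2,5-dienoate | CCOC(=O)/C(C)=C/CC=C(C)C | intermediate
14 | (E)-2,6-dimethylhepta-2,5-dienoic acid | CC(C)=CC/C=C(\C)C(=O)O | intermediate
15 | Meldrum's acid | CC1(C)OC(=O)CC(=O)O1 | starting material
16 | 5-[(E)-1-hydroxy-2,6-dimethylhepta-2,5-dienylidene]-2,2-dimethyl-1,3-dioxane-4,6-dione | CC(C)=CC/C=C(\C)C(O)=C1C(=O)OC(C)(C)OC1=O | intermediate
17 | (E)-4,8-dimethylnona-1,4,7-triene-1,3-dione (acylketene) | CC(C)=CC/C=C(\C)C(=O)C=C=O | intermediate
18 | 2-(trimethylsilyl)ethyl (E)-4,8-dimethyl-3-oxonona-4,7-dienoate | CC(C)=CC/C=C(\C)C(=O)CC(=O)OCC[Si](C)(C)C | intermediate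
19 | 2-(trimethylsilyl)ethyl (E)-2-diazo-4,8-dimethyl-3-oxonona-4,7-dienoate | CC(C)=CC/C=C(\C)C(=O)C(=[N+]=[N-])C(=O)OCC[Si](C)(C)C | intermediate
20 | 2-(trimethylsilyl)ethyl (E)-3,7-dimethyl-2-(oxomethylidene)octa-3,6-dienoate (vinylketene) | CC(C)=CC/C=C(\C)C(=C=O)C(=O)OCC[Si](C)(C)C | intermediate
21 | 4-vinylcyclobutenone: 2-alkyl-3-(triisopropylsilyloxy)cyclobut-2-enone with the ester and the (E)-alkenyl group on C4 (racemic) | O=C1C(CC/C(C)=C/CO[Si](C)(C)C(C)(C)C)=C(O[Si](C(C)C)(C(C)C)C(C)C)C1(C(=O)OCC[Si](C)(C)C)/C(C)=C/CC=C(C)C | intermediate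
22 | dienylketene from ring opening of 21 | O=C=C(CC/C(C)=C/CO[Si](C)(C)C(C)(C)C)/C(O[Si](C(C)C)(C(C)C)C(C)C)=C(C(=O)OCC[Si](C)(C)C)\C(C)=C\CC=C(C)C | intermediate
23 | cyclohexa-2,4-dienone tautomer of 24 (racemic) | O=C1C(CC/C(C)=C/CO[Si](C)(C)C(C)(C)C)=C(O[Si](C(C)C)(C(C)C)C(C)C)C(C(=O)OCC[Si](C)(C)C)=C(C)C1CC=C(C)C | intermediate
24 | 2-(trimethylsilyl)ethyl 3-[(E)-5-(tert-butyldimethylsilyloxy)-3-methylpent-3-enyl]-4-hydroxy-6-methyl-5-(3-methylbut-2-enyl)-2-(triisopropylsilyloxy)benzoate | Oc1c(CC=C(C)C)c(C)c(C(=O)OCC[Si](C)(C)C)c(O[Si](C(C)C)(C(C)C)C(C)C)c1CC/C(C)=C/CO[Si](C)(C)C(C)(C)C | intermediate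
25 | 2-(trimethylsilyl)ethyl 4-hydroxy-3-[(E)-5-hydroxy-3-methylpent-3-enyl]-6-methyl-5-(3-methylbut-2-enyl)-2-(triisopropylsilyloxy)benzoate | Oc1c(CC=C(C)C)c(C)c(C(=O)OCC[Si](C)(C)C)c(O[Si](C(C)C)(C(C)C)C(C)C)c1CC/C(C)=C/CO | intermediate
26 | 2-(trimethylsilyl)ethyl 4-hydroxy-3-[(E)-5-(methoxycarbonyloxy)-3-methylpent-3-enyl]-6-methyl-5-(3-methylbut-2-enyl)-2-(triisopropylsilyloxy)benzoate | Oc1c(CC=C(C)C)c(C)c(C(=O)OCC[Si](C)(C)C)c(O[Si](C(C)C)(C(C)C)C(C)C)c1CC/C(C)=C/COC(=O)OC | intermediate
27 | 2-(trimethylsilyl)ethyl (R)-2,7-dimethyl-8-(3-methylbut-2-enyl)-5-(triisopropylsilyloxy)-2-vinylchroman-6-carboxylate | C=C[C@@]1(C)CCc2c(O[Si](C(C)C)(C(C)C)C(C)C)c(C(=O)OCC[Si](C)(C)C)c(C)c(CC=C(C)C)c2O1 | intermediate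
28 | 1-bromo-2-methylpropene | CC(C)=CBr | starting material
29 | 2-(trimethylsilyl)ethyl (R)-2,7-dimethyl-2-[(E)-4-methylpenta-1,3-dienyl]-8-(3-methylbut-2-enyl)-5-(triisopropylsilyloxy)chroman-6-carboxylate | CC(C)=C/C=C/[C@@]1(C)CCc2c(O[Si](C(C)C)(C(C)C)C(C)C)c(C(=O)OCC[Si](C)(C)C)c(C)c(CC=C(C)C)c2O1 | intermediate
30 | (R)-5-hydroxy-2,7-dimethyl-2-[(E)-4-methylpenta-1,3-dienyl]-8-(3-methylbut-2-enyl)chroman-6-carboxylic acid | CC(C)=C/C=C/[C@@]1(C)CCc2c(O)c(C(=O)O)c(C)c(CC=C(C)C)c2O1 | target

**Count**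
Total steps: 17. Longest linear sequence: 12 steps (from 10 through steps 6–11, then steps 12–17).

**Steps most likely to fail**

1. Step 12 (bears the label). What may go wrong: the Wolff shift takes the alkoxy instead of the alkenyl group, the ketene–ynol ether adduct closes through the ester oxygen instead of through carbon, or the ketene acylates the product phenol. Fallback (known chemistry): the benzannulation is run in its established form with an α-diazo ketone carrying hydrogen at the diazo carbon, and the carboxyl group is put on at the end. It sets out from acid 14 and siloxyalkyne 9 and comes back at target 30.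
   - Acid 14 with MeLi (2.2 equiv, Et2O, 0 °C) should give the methyl ketone (E)-3,7-dimethylocta-3,6-dien-2-one F1.
   - Its kinetic enolate (LiN(SiMe3)2, THF, −78 °C) is acylated with CF3CO2CH2CF3 to the trifluoroacetyl ketone (E)-1,1,1-trifluoro-5,9-dimethyldeca-5,8-diene-2,4-dione F2. Detrifluoroacetylative diazo transfer (MsN3, Et3N, H2O, MeCN) then gives the diazo ketone (E)-1-diazo-3,7-dimethylocta-3,6-dien-2-one F3.
   - Irradiation of F3 with 9 and warming as in step 12 should give the phenol 2-[(E)-5-(tert-butyldimethylsilyloxy)-3-methylpent-3-enyl]-5-methyl-6-(3-methylbut-2-enyl)-3-(triisopropylsilyloxy)phenol F4, which has hydrogen at C6.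
   - The conditions of steps 13 to 16 then lead through the allylic alcohol 2-[(E)-5-hydroxy-3-methylpent-3-enyl]-5-methyl-6-(3-methylbut-2-enyl)-3-(triisopropylsilyloxy)phenol F5, the carbonate (E)-5-[2-hydroxy-4-methyl-3-(3-methylbut-2-enyl)-6-(triisopropylsilyloxy)phenyl]-3-methylpent-2-enyl methyl carbonate F6, the vinylchroman triisopropyl{[(R)-2,7-dimethyl-8-(3-methylbut-2-enyl)-2-vinylchroman-5-yl]oxy}silane F7 and, with 28, the dienylchroman triisopropyl{[(R)-2,7-dimethyl-2-[(E)-4-methylpenta-1,3-dienyl]-8-(3-methylbut-2-enyl)chroman-5-yl]oxy}silane F8.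
   - TBAF frees the chromanol (R)-2,7-dimethyl-2-[(E)-4-methylpenta-1,3-dienyl]-8-(3-methylbut-2-enyl)chroman-5-ol F9. Chelation-controlled ortho-carboxylation at C6, the only free ring position, with MeOMgOCO2Me (DMF, 120 °C, then cold dilute acid; Kolbe–Schmitt type) should give 30.

2. Step 15. What may go wrong: insufficient or reversed enantioselection with the (E)-configured trisubstituted allyl unit on so crowded a phenol. Fallback: the stereocentre is set by reagent-controlled epoxidation and a stereospecific ring closure. It sets out from allylic alcohol 25 and comes back at vinylchroman 27.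
   - Sharpless asymmetric epoxidation of 25 (Ti(OiPr)4, L-(+)-diethyl tartrate, t-BuOOH, 4 Å sieves, CH2Cl2, −20 °C) should give the epoxy alcohol 2-(trimethylsilyl)ethyl 4-hydroxy-3-{2-[(2S,3S)-3-(hydroxymethyl)-2-methyloxiran-2-yl]ethyl}-6-methyl-5-(3-methylbut-2-enyl)-2-(triisopropylsilyloxy)benzoate F10.
   - The C8a phenol opens the epoxide at its tertiary carbon with inversion (6-exo; CSA cat., CH2Cl2, 0 °C) to the diol 2-(trimethylsilyl)ethyl (R)-2-[(S)-1,2-dihydroxyethyl]-2,7-dimethyl-8-(3-methylbut-2-enyl)-5-(triisopropylsilyloxy)chroman-6-carboxylate F11.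
   - NaIO4 (THF/H2O) cleaves the glycol to the aldehyde 2-(trimethylsilyl)ethyl (R)-2-formyl-2,7-dimethyl-8-(3-methylbut-2-enyl)-5-(triisopropylsilyloxy)chroman-6-carboxylate F12, and Wittig methylenation (Ph3P=CH2, THF, 0 °C) gives 27.

3. Step 16. What may go wrong: slow or non-regioselective insertion of the hindered, unactivated alkene, loss of the volatile bromide, re-ionisation of the allylic aryl ether by zerovalent palladium with erosion of C2, or further reaction of the diene. Fallback: the alkene is first made into a nucleophilic coupling partner. It sets out from vinylchroman 27 and comes back at 29.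
   - Cross-metathesis with vinylboronic acid pinacol ester (second-generation Hoveyda–Grubbs catalyst, CH2Cl2, 40 °C) should give the alkenylboronate 2-(trimethylsilyl)ethyl (R)-2,7-dimethyl-8-(3-methylbut-2-enyl)-2-[(E)-2-(4,4,5,5-tetramethyl-1,3,2-dioxaborolan-2-yl)vinyl]-5-(triisopropylsilyloxy)chroman-6-carboxylate F13.
   - Suzuki–Miyaura coupling of F13 with 28 (PdCl2(dppf), K3PO4, THF/H2O, 50 °C) gives 29 with retention of the (E)-geometry.

**Further compounds**
F1 | step 12 | (E)-3,7-dimethylocta-3,6-dien-2-one | CC(C)=CC/C=C(\C)C(C)=O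
F2 | step 12 | (E)-1,1,1-trifluoro-5,9-dimethyldeca-5,8-diene-2,4-dione | CC(C)=CC/C=C(\C)C(=O)CC(=O)C(F)(F)F
F3 | step 12 | (E)-1-diazo-3,7-dimethylocta-3,6-dien-2-one | CC(C)=CC/C=C(\C)C(=O)C=[N+]=[N-]
F4 | step 12 | 2-[(E)-5-(tert-butyldimethylsilyloxy)-3-methylpent-3-enyl]-5-methyl-6-(3-methylbut-2-enyl)-3-(triisopropylsilyloxy)phenol | Oc1c(CC=C(C)C)c(C)cc(O[Si](C(C)C)(C(C)C)C(C)C)c1CC/C(C)=C/CO[Si](C)(C)C(C)(C)C
F5 | step 12 | 2-[(E)-5-hydroxy-3-methylpent-3-enyl]-5-methyl-6-(3-methylbut-2-enyl)-3-(triisopropylsilyloxy)phenol | Oc1c(CC=C(C)C)c(C)cc(O[Si](C(C)C)(C(C)C)C(C)C)c1CC/C(C)=C/CO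
F6 | step 12 | (E)-5-[2-hydroxy-4-methyl-3-(3-methylbut-2-enyl)-6-(triisopropylsilyloxy)phenyl]-3-methylpent-2-enyl methyl carbonate | Oc1c(CC=C(C)C)c(C)cc(O[Si](C(C)C)(C(C)C)C(C)C)c1CC/C(C)=C/COC(=O)OC
F7 | step 12 | triisopropyl{[(R)-2,7-dimethyl-8-(3-methylbut-2-enyl)-2-vinylchroman-5-yl]oxy}silane | C=C[C@@]1(C)CCc2c(O[Si](C(C)C)(C(C)C)C(C)C)cc(C)c(CC=C(C)C)c2O1
F8 | step 12 | triisopropyl{[(R)-2,7-dimethyl-2-[(E)-4-methylpenta-1,3-dienyl]-8-(3-methylbut-2-enyl)chroman-5-yl]oxy}silane | CC(C)=C/C=C/[C@@]1(C)CCc2c(O[Si](C(C)C)(C(C)C)C(C)C)cc(C)c(CC=C(C)C)c2O1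
F9 | step 12 | (R)-2,7-dimethyl-2-[(E)-4-methylpenta-1,3-dienyl]-8-(3-methylbut-2-enyl)chroman-5-ol | CC(C)=C/C=C/[C@@]1(C)CCc2c(O)cc(C)c(CC=C(C)C)c2O1
F10 | step 15 | 2-(trimethylsilyl)ethyl 4-hydroxy-3-{2-[(2S,3S)-3-(hydroxymethyl)-2-methyloxiran-2-yl]ethyl}-6-methyl-5-(3-methylbut-2-enyl)-2-(triisopropylsilyloxy)benzoate | OC[C@@H]1O[C@@]1(C)CCc2c(O)c(CC=C(C)C)c(C)c(C(=O)OCC[Si](C)(C)C)c2O[Si](C(C)C)(C(C)C)C(C)C
F11 | step 15 | 2-(trimethylsilyl)ethyl (R)-2-[(S)-1,2-dihydroxyethyl]-2,7-dimethyl-8-(3-methylbut-2-enyl)-5-(triisopropylsilyloxy)chroman-6-carboxylate | OC[C@H](O)[C@@]1(C)CCc2c(O[Si](C(C)C)(C(C)C)C(C)C)c(C(=O)OCC[Si](C)(C)C)c(C)c(CC=C(C)C)c2O1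
F12 | step 15 | 2-(trimethylsilyl)ethyl (R)-2-formyl-2,7-dimethyl-8-(3-methylbut-2-enyl)-5-(triisopropylsilyloxy)chroman-6-carboxylate | O=C[C@@]1(C)CCc2c(O[Si](C(C)C)(C(C)C)C(C)C)c(C(=O)OCC[Si](C)(C)C)c(C)c(CC=C(C)C)c2O1
F13 | step 16 | 2-(trimethylsilyl)ethyl (R)-2,7-dimethyl-8-(3-methylbut-2-enyl)-2-[(E)-2-(4,4,5,5-tetramethyl-1,3,2-dioxaborolan-2-yl)vinyl]-5-(triisopropylsilyloxy)chroman-6-carboxylate | CC1(C)OB(/C=C/[C@@]2(C)CCc3c(O[Si](C(C)C)(C(C)C)C(C)C)c(C(=O)OCC[Si](C)(C)C)c(C)c(CC=C(C)C)c3O2)OC1(C)C
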